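**Retrosynthetic overview**
1. Target 6 is an ent-labdane (5R,10R,14S). It is disconnected to the acyclic (S)-tetraene diacetate 4 by a proton-initiated head-to-tail bicyclization that copies the labdane biosynthesis; the cyclization is the last step.
2. Ring A forms first (C4–C5 bond), then ring B (C9–C10 bond). The C8 cation is discharged by loss of H9, which gives the 8(9)-alkene.
3. C5 and C10 are set by a chiral Brønsted acid and the E-alkene geometry. C14 is already present and too remote to interfere.
4. Diacetate 4 comes from the (S)-3-methylidene-1,2-diol 3, which comes from the (2R,3R)-epoxy alcohol 2 by hydroxyl-directed epoxide-to-allylic-alcohol isomerization.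
5. Epoxy alcohol 2 comes from all-E geranylgeraniol 1 by asymmetric epoxidation.

Assumption: the (S)-configured binaphthol-derived acid is taken to give the ent (5R,10R) series, because its (R)-enantiomer is the one known to give the normal (5S,10S) series. If the sense were reversed on this substrate, the (R)-acid would be used with no other change. The ligand is made in one alkylation from commercial (S)-BINOL and is recovered.

**Step 1**
Reactants: 1 (2E,6E,10E)-geranylgeraniol
Product: 2 [(2R,3R)-3-methyl-3-[(3E,7E)-4,8,12-trimethyltrideca-3,7,11-trien-1-yl]oxiran-2-yl]methanol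
Conditions: t-BuOOH (2 equiv, decane), Ti(OiPr)4 (5 mol %), D-(−)-diethyl tartrate (7 mol %), 4 Å MS, CH2Cl2, −20 °C
Reagents that add atoms: tert-butyl hydroperoxide, CC(C)(C)OO
Why: Katsuki–Sharpless asymmetric epoxidation, in which the Ti–tartrate catalyst binds the allylic hydroxyl so that only the 2,3-alkene of the four is oxidised, and D-(−)-tartrate gives (2R,3R), the mirror image of the (2S,3S) outcome known for geraniol with L-(+)-tartrate; C2 becomes C14 of the target.

**Step 2**
Reactants: 2 [(2R,3R)-3-methyl-3-[(3E,7E)-4,8,12-trimethyltrideca-3,7,11-trien-1-yl]oxiran-2-yl]methanol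
Product: 3 (2S,6E,10E)-7,11,15-trimethyl-3-methylidenehexadeca-6,10,14-triene-1,2-diol
Conditions: Ti(OiPr)4 (1.5 equiv), CH2Cl2, rt, 12 h; aq tartaric acid work-up
Reagents that add atoms: none
Why: Hydroxyl-directed Lewis-acid isomerization of a 2,3-epoxy alcohol to an allylic 1,2-diol, in which titanium held by the C1 alkoxide opens the tertiary C3–O bond and an isopropoxide ligand removes a proton from the C3 methyl group (cis to the CH2O–Ti arm in the E-derived epoxide) to give the exocyclic methylene; the C2–O bond is never broken, so the carbinol keeps its geometry and is now S only because the CIP priorities change.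

**Step 3**
Reactants: 3 (2S,6E,10E)-7,11,15-trimethyl-3-methylidenehexadeca-6,10,14-triene-1,2-diol
Product: 4 (2S,6E,10E)-7,11,15-trimethyl-3-methylidenehexadeca-6,10,14-triene-1,2-diyl diacetate
Conditions: Ac2O (3 equiv), pyridine, DMAP (5 mol %), CH2Cl2, 0 °C → rt
Reagents that add atoms: acetic anhydride, CC(=O)OC(C)=O
Why: DMAP-catalysed O-acylation of the primary and the secondary allylic hydroxyl; no stereocentre is touched and the two acetates are those of the target.

**Step 4**
Reactants: 4 (2S,6E,10E)-7,11,15-trimethyl-3-methylidenehexadeca-6,10,14-triene-1,2-diyl diacetate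
Product: 6 (2S)-3-methylidene-5-[(4aR,8aR)-2,5,5,8a-tetramethyl-3,4,4a,5,6,7,8,8a-octahydronaphthalen-1-yl]pentane-1,2-diyl diacetate [(5R,10R,14S)-ent-labda-8,13(16)-diene-14,15-diyl diacetate, CNP0227767.1], via ring-A monocycle 5 (not isolated)
Conditions: (S)-2-(2-fluorobenzyloxy)-2'-hydroxy-1,1'-binaphthyl (3.3 equiv), SnCl4 (3 equiv), toluene, −78 °C, 48 h; then CF3CO2H (10 equiv), SnCl4 (1 equiv), i-PrNO2, −78 → −40 °C; aq NaHCO3
Reagents that add atoms: none
Why: Proposed new method: enantioselective proton-initiated polyene cyclization with a chiral Lewis acid-assisted Brønsted acid on a substrate that has no internal terminating nucleophile, in which the bulky chiral acid protonates the terminal isopropylidene on one face as the C4–C5 bond forms (sets C5), the E-alkene and a chair transition state place the C10 methyl anti to H5 when C9 adds to the C10 cation (sets C10, trans fusion), and the C8 cation loses H9; the CF3CO2H/SnCl4 stage re-protonates ring-A-only olefin 5 and the kinetic 7-ene and 8(17)-ene isomers back to the same cations so that they drain to the tetrasubstituted 8(9)-alkene, while the 13(16)-alkene is deactivated by its allylic and homoallylic acetoxy groups and C14 is untouched; the closest known chemistry is the two-stage chiral-acid then achiral-acid cyclization of homofarnesyl ethers and homo(polyprenyl)arenes.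

**Compound list**
1 | (2E,6E,10E)-3,7,11,15-tetramethylhexadeca-2,6,10,14-tetraen-1-ol (geranylgeraniol, commercial, annatto-derived) | CC(C)=CCC/C(C)=C/CC/C(C)=C/CC/C(C)=C/CO | starting material
2 | [(2R,3R)-3-methyl-3-[(3E,7E)-4,8,12-trimethyltrideca-3,7,11-trien-1-yl]oxiran-2-yl]methanol | OC[C@H]1O[C@]1(C)CC/C=C(\C)CC/C=C(\C)CCC=C(C)C | intermediate
3 | (2S,6E,10E)-7,11,15-trimethyl-3-methylidenehexadeca-6,10,14-triene-1,2-diol | C=C(CC/C=C(\C)CC/C=C(\C)CCC=C(C)C)[C@@H](CO)O | intermediate
4 | (2S,6E,10E)-7,11,15-trimethyl-3-methylidenehexadeca-6,10,14-triene-1,2-diyl diacetate | C=C(CC/C=C(\C)CC/C=C(\C)CCC=C(C)C)[C@@H](COC(C)=O)OC(C)=O | intermediate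
5 | (2S,6E)-7-methyl-3-methylidene-9-[(1R)-2,6,6-trimethylcyclohex-2-en-1-yl]non-6-ene-1,2-diyl diacetate (ring-A monocycle, drawn as the endocyclic olefin isomer) | C=C(CC/C=C(\C)CC[C@H]1C(C)=CCCC1(C)C)[C@@H](COC(C)=O)OC(C)=O | intermediate (not isolated)
6 | (2S)-3-methylidene-5-[(4aR,8aR)-2,5,5,8a-tetramethyl-3,4,4a,5,6,7,8,8a-octahydronaphthalen-1-yl]pentane-1,2-diyl diacetate | C=C(CCC1=C(C)CC[C@@H]2C(C)(C)CCC[C@@]12C)[C@@H](COC(C)=O)OC(C)=O | target

**Totals**
Total step count: 4 (the recoverable chiral ligand is a reagent and is not counted).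
Longest linear sequence: 4 (1 → 2 → 3 → 4 → 6).

**Three steps most likely to fail**

Step 4 (highest risk). Three things can go wrong:
- The two acetates may bind SnCl4 and lower the rate and the enantioselectivity.
- Proton loss may stop at the 7-ene or 8(17)-ene, or ring closure may stop at the ring-A stage. The 13(16)-alkene may also trap the C8 cation.
- Imperfect face selectivity gives the (5S,10S,14S) diastereomer. It must be removed by AgNO3-impregnated silica and HPLC, together with olefin isomers.

Fallback: move ring formation ahead of acylation, onto an ether-protected substrate of the class on which this acid is established. It sets out from 3 and comes back at 6. TBSOTf and 2,6-lutidine convert 3 into the bis(tert-butyldimethylsilyl) ether F1. The same two-stage acid treatment closes ring A to the ring-A monocycle bis-silyl ether F2 (not isolated) and then ring B to the bicyclic bis-silyl ether F3. TBAF in THF gives the bicyclic diol F4, where ring diastereomers and olefin isomers are easiest to separate. Ac2O, pyridine and DMAP then give 6.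

Step 2. The proton may be taken from C4 instead of the methyl group, giving the internal 3-ene, or isopropoxide may open the epoxide at C3.

Fallback: replace the Lewis-acid pathway with a base-mediated syn-elimination on the protected epoxide. It sets out from 2 and comes back at 3. TBSCl and imidazole give the epoxy silyl ether F5. LiNEt2 in Et2O–hexane (0 °C to reflux) removes the least hindered β-proton, that of the methyl group, and gives the mono-silylated diol F6. TBAF then gives 3.

Step 1. Enantiomeric excess or conversion may be low on this lipophilic tetraene, and the trisubstituted epoxide is sensitive at work-up.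

Fallback: replace asymmetric catalysis with enzymatic kinetic resolution. It sets out from 1 and comes back at 4. VO(acac)2 (cat.) and t-BuOOH give the racemic epoxy alcohol F7. Ti(OiPr)4, as in step 2, gives the racemic diol F8. Amano lipase PS with vinyl acetate in MTBE first acetylates the primary hydroxyl of both enantiomers, giving the racemic primary monoacetate F9 (not isolated). It then acetylates the secondary hydroxyl of the (S)-enantiomer only (Kazlauskas rule), which gives 4 and leaves the (R)-monoacetate F10, removed by chromatography.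

**Further compounds**
F1 | step 4 | (2S,6E,10E)-1,2-bis(tert-butyldimethylsilyloxy)-7,11,15-trimethyl-3-methylidenehexadeca-6,10,14-triene | C=C(CC/C=C(\C)CC/C=C(\C)CCC=C(C)C)[C@@H](CO[Si](C)(C)C(C)(C)C)O[Si](C)(C)C(C)(C)C
F2 | step 4 | (2S,6E)-1,2-bis(tert-butyldimethylsilyloxy)-7-methyl-3-methylidene-9-[(1R)-2,6,6-trimethylcyclohex-2-en-1-yl]non-6-ene (ring-A monocycle bis-silyl ether, not isolated) | C=C(CC/C=C(\C)CC[C@H]1C(C)=CCCC1(C)C)[C@@H](CO[Si](C)(C)C(C)(C)C)O[Si](C)(C)C(C)(C)C
F3 | step 4 | (5R,10R,14S)-14,15-bis(tert-butyldimethylsilyloxy)-ent-labda-8,13(16)-diene | C=C(CCC1=C(C)CC[C@@H]2C(C)(C)CCC[C@@]12C)[C@@H](CO[Si](C)(C)C(C)(C)C)O[Si](C)(C)C(C)(C)C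
F4 | step 4 | (5R,10R,14S)-ent-labda-8,13(16)-diene-14,15-diol | C=C(CCC1=C(C)CC[C@@H]2C(C)(C)CCC[C@@]12C)[C@@H](CO)O
F5 | step 2 | tert-butyldimethyl{[(2R,3R)-3-methyl-3-[(3E,7E)-4,8,12-trimethyltrideca-3,7,11-trien-1-yl]oxiran-2-yl]methoxy}silane | CC(C)(C)[Si](C)(C)OC[C@H]1O[C@]1(C)CC/C=C(\C)CC/C=C(\C)CCC=C(C)C
F6 | step 2 | (2S,6E,10E)-1-(tert-butyldimethylsilyloxy)-7,11,15-trimethyl-3-methylidenehexadeca-6,10,14-trien-2-ol | C=C(CC/C=C(\C)CC/C=C(\C)CCC=C(C)C)[C@@H](CO[Si](C)(C)C(C)(C)C)O
F7 | step 1 | racemic trans-2,3-epoxygeranylgeraniol (both enantiomers) | OC[C@H]1O[C@]1(C)CC/C=C(\C)CC/C=C(\C)CCC=C(C)C.OC[C@@H]1O[C@@]1(C)CC/C=C(\C)CC/C=C(\C)CCC=C(C)C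
F8 | step 1 | racemic (6E,10E)-7,11,15-trimethyl-3-methylidenehexadeca-6,10,14-triene-1,2-diol (both enantiomers) | C=C(CC/C=C(\C)CC/C=C(\C)CCC=C(C)C)[C@@H](CO)O.C=C(CC/C=C(\C)CC/C=C(\C)CCC=C(C)C)[C@H](CO)O
F9 | step 1 | racemic (6E,10E)-2-hydroxy-7,11,15-trimethyl-3-methylidenehexadeca-6,10,14-trien-1-yl acetate (both enantiomers, not isolated) | C=C(CC/C=C(\C)CC/C=C(\C)CCC=C(C)C)[C@@H](COC(C)=O)O.C=C(CC/C=C(\C)CC/C=C(\C)CCC=C(C)C)[C@H](COC(C)=O)O
F10 | step 1 | (2R,6E,10E)-2-hydroxy-7,11,15-trimethyl-3-methylidenehexadeca-6,10,14-trien-1-yl acetate | C=C(CC/C=C(\C)CC/C=C(\C)CCC=C(C)C)[C@H](COC(C)=O)O
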